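The runs come from a simulation from invented constants; noise was put on by code.

I decide to reckon the asked flask by one number, the gain, and to build it up from the mirror case.

all flasks: added ligand 2.2 mM

| run | left-handed substrate | right-handed substrate | partner | precatalyst | remark | time |
|---|---|---|---|---|---|---|
| ochre | 0.20 M | 0.20 M | 0.40 M | 0.20 mM | run made earlier |  |
| grey | 0.20 M | 0.20 M | 0.40 M | 0.30 mM | run made earlier |  |
| green | 0.30 M | 0.30 M | 0.40 M | 0.40 mM | run made earlier |  |
| flask | 0.20 M | 0.20 M | 0.400 M | 0.40 mM |  | 50 h |

| run | time / h | right-handed substrate / % | left-handed substrate / % |
|---|---|---|---|
| ochre | 4.00 | 49.2 | 48.6 |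
| ochre | 10.0 | 47.7 | 45.7 |
| ochre | 20.0 | 44.5 | 43.2 |
| ochre | 30.0 | 41.4 | 39.3 |
| grey | 2.50 | 50.7 | 50.0 |
| grey | 6.00 | 49.2 | 47.3 |
| grey | 12.0 | 45.4 | 43.3 |
| grey | 30.0 | 39.0 | 35.9 |
| green | 8.00 | 47.6 | 46.0 |
| green | 15.0 | 44.6 | 43.7 |
| green | 25.0 | 41.1 | 39.0 |
| green | 30.0 | 38.7 | 37.9 |

(each reading ± 0.5 percentage points)

- free catalyst is single-handed; left-handed substrate and right-handed substrate are mirror images of each other, charged as a racemate, each of them at the stated concentration
- steps under discussion: partner + precatalyst -> free catalyst + spent reagent; partner + catalyst intermediate B -> free catalyst + right-handed product; free catalyst + added ligand <-> idle complex; free catalyst + left-handed substrate <-> catalyst intermediate A; free catalyst + right-handed substrate <-> catalyst intermediate B; partner + catalyst intermediate A -> free catalyst + left-handed product; left-handed substrate <-> right-handed substrate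

- whether the excess of right-handed substrate over left-handed substrate among what is left of the two reaches 98% by 50 h (yes / no)
- the highest excess of right-handed substrate over left-handed substrate among what is left of the two up to 50 h

I begin with the main step alone. A catalyst blind to hand would turn a racemate over with its two substrates side by side, so their excess stays at zero however deep the run goes. That is the zero of my scale. I call depth minus the natural logarithm of the fraction of the two substrates left.

Then I add the preference of the single-handed catalyst. The selectivity factor s is the depth of the left-handed substrate over that of the right-handed substrate, each in its own charge. Pooling the last readings of the ochre, grey and green runs, I read s as 1.22, with the scatter of those readings in it. While the two fractions lie close, the excess is depth times (s − 1)/(s + 1). That factor is the gain, the excess earned per unit of depth, and here it is 0.101.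

Next comes the depth. In the ochre and grey runs, as in the asked flask, the partner matches the two substrates together. The partner is therefore no excess reagent, and each turnover takes it down together with the two substrates. As my own assumption, I let the rate go with precatalyst times the partner left times the fraction of the two substrates left. The reciprocal of that fraction, less 1, then grows in proportion to precatalyst times time. Scaling this from the last readings of the ochre and grey runs to 0.40 mM over 50 h gives a depth of 0.569.

For the remaining steps I add no term. Whatever the interconversion of the substrates, the idle complex and the waking of the precatalyst do up to 30.0 h lies inside these readings, and beyond that I extrapolate. My excess is 5.74%, far below 98%.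

The forecast says no and 9%, holding that “The excess should rise steadily, with its highest value at the end”.

    partner + precatalyst → free catalyst + spent reagent (k = 1.38 L mol⁻¹ h⁻¹)
    partner + catalyst intermediate B → free catalyst + right-handed product (k = 35.6 L mol⁻¹ h⁻¹)
    free catalyst + added ligand ⇌ idle complex (K = 34000 L mol⁻¹, k = 15.6 L mol⁻¹ h⁻¹)
    free catalyst + left-handed substrate ⇌ catalyst intermediate A (K = 7.32 L mol⁻¹, k = 11800 L mol⁻¹ h⁻¹)
    free catalyst + right-handed substrate ⇌ catalyst intermediate B (K = 14.0 L mol⁻¹, k = 602 L mol⁻¹ h⁻¹)
    partner + catalyst intermediate A → free catalyst + left-handed product (k = 74.7 L mol⁻¹ h⁻¹)
    left-handed substrate ⇌ right-handed substrate (k = 0.00574 h⁻¹)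

The answer for the asked flask is no: its excess reaches 6.43%, with 44.1% of the two substrates turned to product at 50.0 h. That product puts the depth at 0.582, and the gain turns this into 5.88%. The neighbour flask with a quarter of the precatalyst goes to a depth of 0.158, for which the gain gives 1.60%, and the excess in that neighbour flask reaches 2.01%.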